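At early times the readings are small numbers carrying a scatter of 1.5 percentage points: Sunday's flask, the one asked about, shows 7% E and 5% Q at 0.250 h, and Thursday's shows 10% and 1%, so I reckon from the late end and with the fraction left rather than the fraction made.

| setting | Sunday's | Thursday's | flask |
|---|---|---|---|
| X | 1 M | 1 M | 1.0 M |
| L | 0.50 equiv | 0.75 equiv | 0.500 equiv |
| Z | 0.22 mol% | 0.22 mol% | 0.22 mol% |
| remark | the very flask that is asked about, followed so far | run made earlier |  |
| time |  |  | 12 h |

- Sunday's (time / h: E / %, Q / %): 0.250: 7, 5; 0.417: 8, 1; 0.667: 16, 4; 1.00: 19, 8; 1.50: 24, 9; 2.50: 39, 17; 4.00: 48, 19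
- Thursday's (time / h: E / %, Q / %): 0.250: 10, 1; 0.667: 13, 3; 1.33: 24, 9; 2.00: 31, 16; 3.00: 42, 17; 4.00: 51, 19; 5.00: 55, 21

(standard deviation of a reading: 1.5 percentage points)

- ratio of E to Q at 80 s
- ratio of E to Q at 12 h
- which of E and Q there is more of at 12 h



Let f be the fraction of the charge in neither E nor Q. In Sunday's flask f reads 33.0% at 4.00 h, and if the decay is pseudo-first-order, I define N, the number of e-foldings of f by 12 h, as 3.33, which leaves exp(−N) = 3.59%. Thursday's flask, with 0.75 equiv of L, gives 3.61 from its 4.00 h reading, so the two runs tell a similar story. But N says how far the flask has gone and nothing of how the product is shared, so one number is not enough: I add the reading E/Q = 2.53 at 4.00 h and expect it to hold at 12 h, with E ahead.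

The forecast gives E/Q = 40 at 80 s and 2.5 at 12 h, with E ahead, and it reads the late ratio as steady, “with no sign of drifting toward Q”.

The flask gives E/Q = 5.41 at 80 s and 3.16 at 12 h, with E ahead at 68.4% against Q at 21.7%.

    Z + L → Z + E (k = 11.0 M⁻¹ min⁻¹)
    X ⇌ G (K = 0.750, k = 3.70 × 10⁻⁴ min⁻¹)
    X ⇌ L (K = 0.180, k = 0.0490 min⁻¹)
    Z → J (k = 2.00 × 10⁻⁶ min⁻¹)
    X + Z ⇌ Z + Q (K = 2.70, k = 0.860 M⁻¹ min⁻¹)

In this flask X, L and G together hold 9.89% at 12 h, more than exp(−N) gave, which counts as 2.31 e-foldings, fewer than N. In this flask Q stands at 22.0% at 6.00 h and 21.7% at 12.0 h while E climbs from 57.1% to 68.4%, and at 12.0 h the forward rate of X to L is 26 times that of X to Q.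

For a second flask with 0.88 mol% of Z, if N is taken proportional to Z, N becomes 13.3, so exp(−N) is <0.001%. That flask holds 3.45% in X, L and G at 12 h, more than this reckoning gave, with Q at 10.3%, E at 86.2% and E/Q at 8.36.

(The data stem from a simulated flask with constants of no real substance; noise was put on by code.)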